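The flavonol half is disconnected at C3–C4 and O1–C8a. Its ring A carries oxygen at C5, C7 and C8a. These positions are ortho or para to C4a and therefore activated by the C4 carbonyl, so the ring enters as a 2,4,6-trifluorobenzoyl unit. In one operation an α-aryloxy ketone enolate is C-aroylated and the diketonate closes pyranone ring C by displacing an ortho fluoride. The precursor is a 4-benzyloxyphenacyl aryl ether that already contains the C3–O–C4' interflavonoid link and, masked as a dioxolane, the future flavanone C2. The two remaining fluorides become benzyl ethers, the 2S centre comes from a thiourea-catalysed oxa-Michael closure, and one hydrogenolysis ends the route.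

Key step: step 3

Assumption: the quinidine-derived thiourea is taken to deliver the 2S series. Its quinine-derived pseudo-enantiomer is equally available and takes its place should a CD check of 16 show the opposite sense.
Assumption: alkylidene 13 is drawn as the E isomer (aryl trans to the ester), the geometry expected for Knoevenagel products of aroylacetates. This geometry is not carried into the target.

Step 1
Reactants: 1 4-hydroxybenzaldehyde; 2 2-bromo-1-[4-(benzyloxy)phenyl]ethan-1-one
Product: 3 4-{2-[4-(benzyloxy)phenyl]-2-oxoethoxy}benzaldehyde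
Conditions: K2CO3 (1.5 equiv), acetone, 40 °C
Reagents that add atoms: none
Why: Williamson ether synthesis in which the phenoxide of 1 displaces the primary α-keto bromide of 2 by SN2, and alkylating before acetalisation avoids handling the labile acetal of a free para-hydroxybenzaldehyde.

Step 2
Reactants: 3 4-{2-[4-(benzyloxy)phenyl]-2-oxoethoxy}benzaldehyde
Product: 4 1-[4-(benzyloxy)phenyl]-2-[4-(1,3-dioxolan-2-yl)phenoxy]ethan-1-one
Conditions: HOCH2CH2OH (1.5 equiv), pyridinium p-toluenesulfonate (5 mol %), toluene, reflux, Dean–Stark trap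
Reagents that add atoms: ethylene glycol, OCCO
Why: Acid-catalysed acetalisation with water removal should be chemoselective because the aldehyde reacts far faster than the hindered, donor-deactivated aryl ketone, whose oxocarbenium ion is further disfavoured by the α-aryloxy group.

Step 3
Reactants: 4 1-[4-(benzyloxy)phenyl]-2-[4-(1,3-dioxolan-2-yl)phenoxy]ethan-1-one; 5 2,4,6-trifluorobenzoyl chloride
Product: 7 2-[4-(benzyloxy)phenyl]-3-[4-(1,3-dioxolan-2-yl)phenoxy]-5,7-difluoro-4H-chromen-4-one, via 2-aryloxy-1,3-diketone 6 (not isolated)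
Conditions: LiN(SiMe3)2 (2.1 equiv), THF, −78 °C; 5 (1.05 equiv), −78 → 0 °C; then K2CO3 (1.0 equiv), DMSO, 60 °C
Reagents that add atoms: none
Why: The first equivalent of LiN(SiMe3)2 converts 4 into its lithium enolate, which attacks acid chloride 5 through carbon (C3–C4 bond) to give diketone 6; the second equivalent deprotonates 6 as it forms, so no enolate of 4 is lost to proton transfer. After lithium is exchanged for potassium in the polar medium, which loosens the chelate, the diketonate oxygen on the 4-benzyloxybenzoyl side adds to an ortho carbon of the trifluorophenyl ring and the Meisenheimer complex expels fluoride (O1–C8a bond). The closest known reaction type is the one-pot aroylation of ketone enolates with 2-fluorobenzoyl chlorides followed by intramolecular SNAr to flavones, which is related to the cycloacylation used for fluoroquinolones. Ring C closes as a six-membered ring by intramolecular addition–elimination at an aromatic carbon, whereas the other diketonate oxygen could only form a four-membered ring and stays idle. No stereocentre is created. The step needs C- over O-acylation, which the tightly bound lithium counter-ion, the low temperature and the chelating α-aryloxy oxygen should secure, and it needs no regiocontrol in the SNAr because the two ortho fluorines of 5 are equivalent, while the remaining two fluorines lie out of reach of the tethered oxygen and the dioxolane and benzyl ether are inert to base.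

Step 4
Reactants: 7 2-[4-(benzyloxy)phenyl]-3-[4-(1,3-dioxolan-2-yl)phenoxy]-5,7-difluoro-4H-chromen-4-one
Product: 9 4-({5,7-bis(benzyloxy)-2-[4-(benzyloxy)phenyl]-4-oxo-4H-chromen-3-yl}oxy)benzaldehyde, via tribenzyl dioxolane 8 (not isolated)
Conditions: BnOH (3.0 equiv), NaH (2.6 equiv), THF, 0 °C; 7, THF–DMSO, 60 °C; then 1 M aq. HCl, THF, rt
Reagents that add atoms: benzyl alcohol, OCc1ccccc1; water, O
Why: Twofold SNAr is expected because C5–F and C7–F are ortho and para to C4a and thus activated by the C4 carbonyl, the alkoxy group that enters first sits meta to the remaining fluoride and hardly slows the second displacement, and the acidic finish effects acetal hydrolysis of the electron-rich aryl dioxolane without touching the benzyl ethers.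

Step 5
Reactants: 10 1-(2,6-dihydroxy-4-methoxyphenyl)ethan-1-one
Product: 11 1-[2-(benzyloxy)-6-hydroxy-4-methoxyphenyl]ethan-1-one
Conditions: BnBr (1.0 equiv), K2CO3 (1.1 equiv), acetone, reflux
Reagents that add atoms: benzyl bromide, BrCc1ccccc1
Why: Williamson mono-O-alkylation of a symmetric substrate should stop at 11 because, after the first benzylation, the remaining hydroxyl is locked in a hydrogen bond to the carbonyl and is much less nucleophilic.

Step 6
Reactants: 11 1-[2-(benzyloxy)-6-hydroxy-4-methoxyphenyl]ethan-1-one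
Product: 12 tert-butyl 3-[2-(benzyloxy)-6-hydroxy-4-methoxyphenyl]-3-oxopropanoate
Conditions: LiN(SiMe3)2 (3.2 equiv), THF, −78 °C; Boc2O (1.1 equiv), −78 → −20 °C; AcOH quench
Reagents that add atoms: di-tert-butyl dicarbonate, CC(C)(C)OC(=O)OC(=O)OC(C)(C)C
Why: This is a Claisen-type C-acylation of the phenoxide–enolate dianion, in which the carbon deprotonated last is the most nucleophilic site, any carbonate formed at the phenoxide oxygen is funnelled to the same product by Baker–Venkataraman-type O-to-C transfer, and the third equivalent of base stores 12 as its stabilised enolate.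

Step 7
Reactants: 9 4-({5,7-bis(benzyloxy)-2-[4-(benzyloxy)phenyl]-4-oxo-4H-chromen-3-yl}oxy)benzaldehyde; 12 tert-butyl 3-[2-(benzyloxy)-6-hydroxy-4-methoxyphenyl]-3-oxopropanoate
Product: 13 tert-butyl (E)-2-[2-(benzyloxy)-6-hydroxy-4-methoxybenzoyl]-3-[4-({5,7-bis(benzyloxy)-2-[4-(benzyloxy)phenyl]-4-oxo-4H-chromen-3-yl}oxy)phenyl]prop-2-enoate
Conditions: piperidine (20 mol %), AcOH (20 mol %), 4 Å MS, toluene, rt
Reagents that add atoms: none
Why: Knoevenagel condensation through the iminium ion of 9 runs under buffered conditions that spare the pyranone, which a hydroxide-mediated chalcone synthesis would expose to ring opening, and the bulky tert-butyl ester and the chelated phenol should hold back premature closure.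

Step 8
Reactants: 13 tert-butyl (E)-2-[2-(benzyloxy)-6-hydroxy-4-methoxybenzoyl]-3-[4-({5,7-bis(benzyloxy)-2-[4-(benzyloxy)phenyl]-4-oxo-4H-chromen-3-yl}oxy)phenyl]prop-2-enoate
Product: 16 (2S)-5-(benzyloxy)-2-[4-({5,7-bis(benzyloxy)-2-[4-(benzyloxy)phenyl]-4-oxo-4H-chromen-3-yl}oxy)phenyl]-7-methoxy-2,3-dihydro-4H-chromen-4-one, via trans-flavanone-3-carboxylic tert-butyl ester 14 (not isolated), via flavanone-3-carboxylic acid 15 (not isolated)
Conditions: 1-[3,5-bis(trifluoromethyl)phenyl]-3-[(9R)-6'-methoxycinchonan-9-yl]thiourea (10 mol %), toluene, −25 °C; then TsOH·H2O (0.5 equiv), 80 °C; acid wash and chromatography to remove the sulfur-containing catalyst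
Reagents that add atoms: none
Why: In this bifunctional-thiourea-catalysed enantioselective intramolecular oxa-Michael addition (6-endo-trig) of an alkylidene β-keto ester, the thiourea binds the dicarbonyl unit while the quinuclidine nitrogen guides the phenol to one face of the β-carbon, which sets C2 as S, and acid then removes isobutene and CO2 so that the labile C3 centre vanishes without touching C2.

Step 9
Reactants: 16 (2S)-5-(benzyloxy)-2-[4-({5,7-bis(benzyloxy)-2-[4-(benzyloxy)phenyl]-4-oxo-4H-chromen-3-yl}oxy)phenyl]-7-methoxy-2,3-dihydro-4H-chromen-4-one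
Product: 17 (2S)-2-(4-{[5,7-dihydroxy-2-(4-hydroxyphenyl)-4-oxo-4H-chromen-3-yl]oxy}phenyl)-5-hydroxy-7-methoxy-2,3-dihydro-4H-chromen-4-one (CNP0173006.1)
Conditions: H2 (1 atm), 10% Pd/C, THF–MeOH, rt
Reagents that add atoms: none
Why: Catalytic hydrogenolysis under neutral conditions at one atmosphere should cleave the four aryl benzyl ethers much faster than the cyclic benzylic C2–O1 bond and should leave the methyl ether, both carbonyls, the flavonol C2=C3 bond and the base-sensitive C2 stereocentre untouched.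

Compound list
1 | 4-hydroxybenzaldehyde | O=Cc1ccc(O)cc1 | starting material
2 | 2-bromo-1-[4-(benzyloxy)phenyl]ethan-1-one | O=C(CBr)c1ccc(OCc2ccccc2)cc1 | starting material
3 | 4-{2-[4-(benzyloxy)phenyl]-2-oxoethoxy}benzaldehyde | O=Cc1ccc(OCC(=O)c2ccc(OCc3ccccc3)cc2)cc1 | intermediate
4 | 1-[4-(benzyloxy)phenyl]-2-[4-(1,3-dioxolan-2-yl)phenoxy]ethan-1-one | O=C(COc1ccc(cc1)C1OCCO1)c1ccc(OCc2ccccc2)cc1 | intermediate
5 | 2,4,6-trifluorobenzoyl chloride | O=C(Cl)c1c(F)cc(F)cc1F | starting material
6 | 1-[4-(benzyloxy)phenyl]-2-[4-(1,3-dioxolan-2-yl)phenoxy]-3-(2,4,6-trifluorophenyl)propane-1,3-dione (racemic, enolisable) | O=C(c1ccc(OCc2ccccc2)cc1)C(Oc1ccc(cc1)C1OCCO1)C(=O)c1c(F)cc(F)cc1F | intermediate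
7 | 2-[4-(benzyloxy)phenyl]-3-[4-(1,3-dioxolan-2-yl)phenoxy]-5,7-difluoro-4H-chromen-4-one | O=c1c(Oc2ccc(cc2)C2OCCO2)c(-c2ccc(OCc3ccccc3)cc2)oc2cc(F)cc(F)c12 | intermediate
8 | 5,7-bis(benzyloxy)-2-[4-(benzyloxy)phenyl]-3-[4-(1,3-dioxolan-2-yl)phenoxy]-4H-chromen-4-one | O=c1c(Oc2ccc(cc2)C2OCCO2)c(-c2ccc(OCc3ccccc3)cc2)oc2cc(OCc3ccccc3)cc(OCc3ccccc3)c12 | intermediate
9 | 4-({5,7-bis(benzyloxy)-2-[4-(benzyloxy)phenyl]-4-oxo-4H-chromen-3-yl}oxy)benzaldehyde | O=Cc1ccc(Oc2c(-c3ccc(OCc4ccccc4)cc3)oc3cc(OCc4ccccc4)cc(OCc4ccccc4)c3c2=O)cc1 | intermediate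
10 | 1-(2,6-dihydroxy-4-methoxyphenyl)ethan-1-one | COc1cc(O)c(C(C)=O)c(O)c1 | starting material
11 | 1-[2-(benzyloxy)-6-hydroxy-4-methoxyphenyl]ethan-1-one | COc1cc(O)c(C(C)=O)c(OCc2ccccc2)c1 | intermediate
12 | tert-butyl 3-[2-(benzyloxy)-6-hydroxy-4-methoxyphenyl]-3-oxopropanoate | COc1cc(O)c(C(=O)CC(=O)OC(C)(C)C)c(OCc2ccccc2)c1 | intermediate
13 | tert-butyl (E)-2-[2-(benzyloxy)-6-hydroxy-4-methoxybenzoyl]-3-[4-({5,7-bis(benzyloxy)-2-[4-(benzyloxy)phenyl]-4-oxo-4H-chromen-3-yl}oxy)phenyl]prop-2-enoate | CC(C)(C)OC(=O)/C(C(=O)c1c(O)cc(OC)cc1OCc1ccccc1)=C/c1ccc(Oc2c(-c3ccc(OCc4ccccc4)cc3)oc3cc(OCc4ccccc4)cc(OCc4ccccc4)c3c2=O)cc1 | intermediate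
14 | tert-butyl (2S,3R)-5-(benzyloxy)-2-[4-({5,7-bis(benzyloxy)-2-[4-(benzyloxy)phenyl]-4-oxo-4H-chromen-3-yl}oxy)phenyl]-7-methoxy-4-oxochromane-3-carboxylate (2,3-trans, C3 epimerisable) | COc1cc(OCc2ccccc2)c2c(c1)O[C@H](c1ccc(Oc3c(-c4ccc(OCc5ccccc5)cc4)oc4cc(OCc5ccccc5)cc(OCc5ccccc5)c4c3=O)cc1)[C@@H](C(=O)OC(C)(C)C)C2=O | intermediate
15 | (2S,3R)-5-(benzyloxy)-2-[4-({5,7-bis(benzyloxy)-2-[4-(benzyloxy)phenyl]-4-oxo-4H-chromen-3-yl}oxy)phenyl]-7-methoxy-4-oxochromane-3-carboxylic acid | COc1cc(OCc2ccccc2)c2c(c1)O[C@H](c1ccc(Oc3c(-c4ccc(OCc5ccccc5)cc4)oc4cc(OCc5ccccc5)cc(OCc5ccccc5)c4c3=O)cc1)[C@@H](C(=O)O)C2=O | intermediate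
16 | (2S)-5-(benzyloxy)-2-[4-({5,7-bis(benzyloxy)-2-[4-(benzyloxy)phenyl]-4-oxo-4H-chromen-3-yl}oxy)phenyl]-7-methoxy-2,3-dihydro-4H-chromen-4-one | COc1cc(OCc2ccccc2)c2c(c1)O[C@H](c1ccc(Oc3c(-c4ccc(OCc5ccccc5)cc4)oc4cc(OCc5ccccc5)cc(OCc5ccccc5)c4c3=O)cc1)CC2=O | intermediate
17 | (2S)-2-(4-{[5,7-dihydroxy-2-(4-hydroxyphenyl)-4-oxo-4H-chromen-3-yl]oxy}phenyl)-5-hydroxy-7-methoxy-2,3-dihydro-4H-chromen-4-one | COc1cc(O)c2c(c1)O[C@H](c1ccc(Oc3c(-c4ccc(O)cc4)oc4cc(O)cc(O)c4c3=O)cc1)CC2=O | target

Total step count: 9. Longest linear sequence: 7 (steps 1, 2, 3, 4, 7, 8, 9). Steps 5 and 6 form the ring A branch that joins at step 7.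

Steps most likely to fail

Step 3. The enolate may be acylated at oxygen or acylated twice, or ring closure may stall at the chelated diketonate stage. The fallback sets out from 4 and replaces the acylation by an aldol addition followed by oxidation, so that attack through carbon is the only productive path. The lithium enolate of 4 (LiN(SiMe3)2, 1.05 equiv, THF, −78 °C) is added to commercial 2,4,6-trifluorobenzaldehyde. This should give the β-hydroxy ketone 1-[4-(benzyloxy)phenyl]-2-[4-(1,3-dioxolan-2-yl)phenoxy]-3-hydroxy-3-(2,4,6-trifluorophenyl)propan-1-one F1, as a diastereomer mixture of no consequence. Oxidation with Dess–Martin periodinane buffered by NaHCO3 in CH2Cl2 should then deliver diketone 6, this time isolated. K2CO3 in DMSO at 60 °C closes 6 to 7, where the route is rejoined.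

Step 8. Facial selectivity may suffer from uncatalysed background closure, and the enantiomeric purity may erode through reversible ring opening during the hot acidic decarboxylation. The fallback sets out from 9 and 11 and gives up catalytic ring closure in favour of a kinetic resolution.
- Claisen–Schmidt condensation (KOH, EtOH–THF, rt) should give the chalcone (E)-1-[2-(benzyloxy)-6-hydroxy-4-methoxyphenyl]-3-[4-({5,7-bis(benzyloxy)-2-[4-(benzyloxy)phenyl]-4-oxo-4H-chromen-3-yl}oxy)phenyl]prop-2-en-1-one F2.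
- NaOAc in refluxing EtOH closes F2 to the racemic tetrabenzyl flavanone F3. The 6'-alkoxy group favours the closed form.
- Asymmetric transfer hydrogenation with RuCl(p-cymene)[(R,R)-TsDPEN] and HCO2H–NEt3 in EtOAc at rt should reduce the matched 2R antipode to the cis-(2R,4R)-flavan-4-ol F4.
- The 2S ketone should be left untouched and is separated by chromatography as 16, where the route is rejoined.

Step 6. Acylation may occur at the phenoxide or enolate oxygen instead of carbon, or the product anion may lactonise with loss of tert-butoxide. The fallback sets out from 11 and makes the acyl transfer intramolecular and stepwise. Boc2O, NEt3 and catalytic DMAP in CH2Cl2 should give the isolated carbonate 2-acetyl-3-(benzyloxy)-5-methoxyphenyl tert-butyl carbonate F5. LiN(SiMe3)2 (2.2 equiv, THF, −78 → 0 °C) then enolises the acetyl group and triggers a Baker–Venkataraman-type O-to-C migration through a six-membered transition state. This gives 12, where the route is rejoined.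

Further compounds
F1 | step 3 | 1-[4-(benzyloxy)phenyl]-2-[4-(1,3-dioxolan-2-yl)phenoxy]-3-hydroxy-3-(2,4,6-trifluorophenyl)propan-1-one (racemic diastereomer mixture) | O=C(c1ccc(OCc2ccccc2)cc1)C(Oc1ccc(cc1)C1OCCO1)C(O)c1c(F)cc(F)cc1F
F2 | step 8 | (E)-1-[2-(benzyloxy)-6-hydroxy-4-methoxyphenyl]-3-[4-({5,7-bis(benzyloxy)-2-[4-(benzyloxy)phenyl]-4-oxo-4H-chromen-3-yl}oxy)phenyl]prop-2-en-1-one | COc1cc(O)c(C(=O)/C=C/c2ccc(Oc3c(-c4ccc(OCc5ccccc5)cc4)oc4cc(OCc5ccccc5)cc(OCc5ccccc5)c4c3=O)cc2)c(OCc2ccccc2)c1
F3 | step 8 | racemic 5-(benzyloxy)-2-[4-({5,7-bis(benzyloxy)-2-[4-(benzyloxy)phenyl]-4-oxo-4H-chromen-3-yl}oxy)phenyl]-7-methoxy-2,3-dihydro-4H-chromen-4-one | COc1cc(OCc2ccccc2)c2c(c1)OC(c1ccc(Oc3c(-c4ccc(OCc5ccccc5)cc4)oc4cc(OCc5ccccc5)cc(OCc5ccccc5)c4c3=O)cc1)CC2=O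
F4 | step 8 | 3-{4-[(2R,4R)-5-(benzyloxy)-4-hydroxy-7-methoxychroman-2-yl]phenoxy}-5,7-bis(benzyloxy)-2-[4-(benzyloxy)phenyl]-4H-chromen-4-one (2,4-cis) | COc1cc(OCc2ccccc2)c2c(c1)O[C@@H](c1ccc(Oc3c(-c4ccc(OCc5ccccc5)cc4)oc4cc(OCc5ccccc5)cc(OCc5ccccc5)c4c3=O)cc1)C[C@H]2O
F5 | step 6 | 2-acetyl-3-(benzyloxy)-5-methoxyphenyl tert-butyl carbonate | COc1cc(OC(=O)OC(C)(C)C)c(C(C)=O)c(OCc2ccccc2)c1
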